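**Plan**

1. Cuts, in order: (i) the enone C(=O)–Cα bond, together with C8–C(=O), giving a C8 aryl iodide, CO and an (E)-styrylboronic acid; (ii) C8–I to C8–H; (iii) pyran O1–C2, giving an (S)-prenyl epoxide between two equivalent phenol oxygens; (iv) the aryl–CH2 (prenyl) bond.
2. Forward: 5-methoxyresorcinol is prenylated between its two MOM ethers and epoxidised, and the pyran (the only ring made) is closed 6-endo by acid. Silylation and C8 iodination follow, then chroman, CO and styryl unit are joined in one catalytic operation; desilylation ends the route.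
3. Enabling feature: C8 of the benzene ring is the one carbon flanked by two ether oxygens (pyran O1 and the oxygen of the 7-OMe). This directs lithiation/iodination to C8, and the di-ortho-alkoxy aryl–Pd formed there takes up CO before it couples, so the ketone carbon and the C(=O)–Cα bond arrive together.
4. Stereochemistry: C3 (S) is set by the catalyst-controlled Shi epoxidation and kept in the ring closure, which never breaks the C3–O bond. The E-alkene comes from syn-hydroboration of a terminal alkyne and is retained in the coupling.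

Key step: step 9

Remark: the stereocentre is read as (3S) on the chromane (OH > C2 > C4 > H); the L-fructose-derived (ent-)Shi ketone is taken as an available catalyst.

**Step 1**
Reactants: 1 (5-methoxyresorcinol)
Product: 2 bis-MOM ether 1-methoxy-3,5-bis(methoxymethoxy)benzene
Conditions: MOMCl (2.5 equiv), i-Pr2NEt (3 equiv), CH2Cl2, 0 °C → rt
Reagents that add atoms: chloromethyl methyl ether (MOMCl), COCCl
Why: Williamson-type O-alkylation of both phenols (MOM protection) should proceed cleanly and installs the two acetal ethers that direct the metalation of step 2.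

**Step 2**
Reactants: 2 (bis-MOM ether); 3 (prenyl bromide)
Product: 5 prenyl arene 5-methoxy-1,3-bis(methoxymethoxy)-2-(3-methylbut-2-en-1-yl)benzene, via aryllithium 4 (not isolated)
Conditions: n-BuLi (1.1 equiv), THF, 0 °C; CuI (10 mol%), then 3, −78 °C → rt
Reagents that add atoms: none
Why: Directed ortho-metalation should occur at the C–H between the two OMOM groups, the most acidic and doubly chelated site (each position next to OMe has only one MOM neighbour), and copper-assisted SN2 allylation of the aryllithium should give the linear prenyl arene.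

**Step 3**
Reactants: 5 (prenyl arene)
Product: 6 (S)-epoxide (3S)-3-[4-methoxy-2,6-bis(methoxymethoxy)benzyl]-2,2-dimethyloxirane
Conditions: ent-Shi ketone (30 mol%), Oxone, K2CO3, Bu4NHSO4, MeCN–DMM/aq. Na2B4O7–EDTA (pH ≈ 10.5), 0 °C
Reagents that add atoms: Oxone (potassium peroxymonosulfate), [K+].[O-]S(=O)(=O)OO
Why: Shi asymmetric epoxidation, in which the chiral dioxirane attacks the electron-rich trisubstituted alkene through the spiro transition state; the D-fructose ketone gives the (R) series for R–CH=CMe2 alkenes, so its enantiomer should give the (S)-epoxide and thereby fix C3 of the target.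

**Step 4**
Reactants: 6 ((S)-epoxide)
Product: 8 chromanediol (3S)-7-methoxy-2,2-dimethylchromane-3,5-diol, via mono-MOM chromanol 7 (not isolated)
Conditions: TsOH·H2O (0.2 equiv), CH2Cl2–MeOH 10:1, 0 °C → rt; then conc. HCl (cat.), MeOH, 40 °C
Reagents that add atoms: none
Why: Acidic MOM cleavage with in situ acid-catalysed phenol–epoxide cyclisation, in which an ortho oxygen (free, or still carrying its MOM group, which then leaves to methanol) attacks the tertiary carbon of the protonated epoxide (Markovnikov, 6-endo); C3–O is untouched so (S) is retained, both ortho oxygens are equivalent so only one chroman can form, and methanolysis removes the second MOM.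

**Step 5**
Reactants: 8 (chromanediol)
Product: 9 bis-TIPS ether (3S)-7-methoxy-2,2-dimethyl-3,5-bis(triisopropylsilyloxy)chromane
Conditions: TIPSOTf (2.5 equiv), 2,6-lutidine (3.5 equiv), CH2Cl2, 0 °C → rt
Reagents that add atoms: triisopropylsilyl triflate (TIPSOTf), CC(C)[Si](OS(=O)(=O)C(F)(F)F)(C(C)C)C(C)C
Why: Silylation with the reactive triflate should cover both the phenol and the hindered secondary alcohol, and the bulky, poorly coordinating OTIPS on C5 then shields C6 in step 6.

**Step 6**
Reactants: 9 (bis-TIPS ether)
Product: 11 aryl iodide (3S)-8-iodo-7-methoxy-2,2-dimethyl-3,5-bis(triisopropylsilyloxy)chromane, via C8-aryllithium 10 (not isolated)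
Conditions: n-BuLi (1.3 equiv), TMEDA (1.3 equiv), THF, 0 °C; then I2, −78 °C → rt
Reagents that add atoms: iodine, II
Why: Directed ortho-metalation followed by iodine quench; C8–H lies between the pyran oxygen O1 and the 7-OMe oxygen (1,3-dialkoxyarene, cooperative direction), whereas C6 is flanked by the non-coordinating OTIPS, so lithiation should occur at C8.

**Step 7**
Reactants: 12 (4-ethynylphenol)
Product: 13 (4-ethynylphenoxy)triisopropylsilane
Conditions: TIPSCl (1.2 equiv), imidazole (2 equiv), DMF, rt
Reagents that add atoms: triisopropylsilyl chloride (TIPSCl), CC(C)[Si](Cl)(C(C)C)C(C)C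
Why: Imidazole-assisted silylation of the phenol is standard and gives a base-robust aryl silyl ether that leaves with the other silyl groups in the last step.

**Step 8**
Reactants: 13 (silyl-protected alkyne)
Product: 15 (E)-alkenylboronic acid [(E)-2-{4-[(triisopropylsilyl)oxy]phenyl}ethenyl]boronic acid, via catechol boronate 14 (not isolated)
Conditions: catecholborane (1.2 equiv), THF, 65 °C; then H2O, rt
Reagents that add atoms: catecholborane, B1Oc2ccccc2O1; water, O
Why: Brown hydroboration of a terminal alkyne is a syn, anti-Markovnikov addition that places boron on the terminal carbon and sets the E geometry, and hydrolysis of the catechol ester should give the boronic acid.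

**Step 9**
Reactants: 11 (aryl iodide); 15 ((E)-alkenylboronic acid)
Product: 16 tris-TIPS chalcone (E)-1-[(3S)-7-methoxy-2,2-dimethyl-3,5-bis(triisopropylsilyloxy)chroman-8-yl]-3-{4-[(triisopropylsilyl)oxy]phenyl}prop-2-en-1-one
Conditions: Pd-PEPPSI-IPr (5 mol%), Cs2CO3 (3 equiv), CO (3 bar), chlorobenzene, 80 °C
Reagents that add atoms: carbon monoxide, [C-]#[O+]
Why: Pd(0)–NHC inserts into the C8–I bond, CO insertion gives the aroyl–Pd(II) species, the (E)-alkenylboronate transmetalates with retention, and reductive elimination forges the C(=O)–Cα bond of the enone. The closest known reaction type is the carbonylative Suzuki–Miyaura coupling of di-ortho-substituted aryl iodides with boronic acids under bulky NHC–Pd catalysis. No ring is closed and no stereocentre is created: the (S)-C3 centre is remote and untouched, and the E geometry is carried over from the boronic acid. The selectivity needed is ketone formation over direct CO-free coupling and over protodeiodination; the two ortho oxygens (O1 and OMe) slow transmetalation at the aryl–Pd stage so that CO insertion should come first, and CO pressure reinforces this. All hydroxyl groups are silylated, so no phenoxide or alkoxide can intercept the aroyl–Pd as an ester; partial loss of an aryl silyl group would be harmless because the next step removes them all.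

**Step 10**
Reactants: 16 (tris-TIPS chalcone)
Product: 17 target (E)-1-[(3S)-3,5-dihydroxy-7-methoxy-2,2-dimethylchroman-8-yl]-3-(4-hydroxyphenyl)prop-2-en-1-one
Conditions: TBAF (6 equiv), AcOH (6 equiv), THF, 0 °C → 40 °C
Reagents that add atoms: none
Why: Fluoride-driven Si–O cleavage (global desilylation) should free the two phenols quickly and the hindered 3-OH more slowly; the acetic acid buffer protects the enone, and with both carbonyl-flanking oxygens alkylated no flavanone closure is possible.

**Compound list**

1 | 5-methoxyresorcinol (5-methoxybenzene-1,3-diol) | COc1cc(O)cc(O)c1 | starting material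
2 | 1-methoxy-3,5-bis(methoxymethoxy)benzene | COc1cc(OCOC)cc(OCOC)c1 | intermediate
3 | prenyl bromide (1-bromo-3-methylbut-2-ene) | CC(C)=CCBr | starting material
4 | [4-methoxy-2,6-bis(methoxymethoxy)phenyl]lithium | COc1cc(OCOC)c([Li])c(OCOC)c1 | intermediate
5 | 5-methoxy-1,3-bis(methoxymethoxy)-2-(3-methylbut-2-en-1-yl)benzene | COc1cc(OCOC)c(CC=C(C)C)c(OCOC)c1 | intermediate
6 | (3S)-3-[4-methoxy-2,6-bis(methoxymethoxy)benzyl]-2,2-dimethyloxirane | CC1(C)O[C@H]1Cc1c(OCOC)cc(OC)cc1OCOC | intermediate
7 | (3S)-7-methoxy-5-(methoxymethoxy)-2,2-dimethylchroman-3-ol | COCOc1cc(OC)cc2c1C[C@H](O)C(C)(C)O2 | intermediate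
8 | (3S)-7-methoxy-2,2-dimethylchromane-3,5-diol | COc1cc(O)c2c(c1)OC(C)(C)[C@@H](O)C2 | intermediate
9 | (3S)-7-methoxy-2,2-dimethyl-3,5-bis(triisopropylsilyloxy)chromane | COc1cc(O[Si](C(C)C)(C(C)C)C(C)C)c2c(c1)OC(C)(C)[C@@H](O[Si](C(C)C)(C(C)C)C(C)C)C2 | intermediate
10 | [(3S)-7-methoxy-2,2-dimethyl-3,5-bis(triisopropylsilyloxy)chroman-8-yl]lithium | COc1cc(O[Si](C(C)C)(C(C)C)C(C)C)c2c(c1[Li])OC(C)(C)[C@@H](O[Si](C(C)C)(C(C)C)C(C)C)C2 | intermediate
11 | (3S)-8-iodo-7-methoxy-2,2-dimethyl-3,5-bis(triisopropylsilyloxy)chromane | COc1cc(O[Si](C(C)C)(C(C)C)C(C)C)c2c(c1I)OC(C)(C)[C@@H](O[Si](C(C)C)(C(C)C)C(C)C)C2 | intermediate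
12 | 4-ethynylphenol | C#Cc1ccc(O)cc1 | starting material
13 | (4-ethynylphenoxy)triisopropylsilane | C#Cc1ccc(O[Si](C(C)C)(C(C)C)C(C)C)cc1 | intermediate
14 | 2-[(E)-2-{4-[(triisopropylsilyl)oxy]phenyl}ethenyl]-1,3,2-benzodioxaborole | CC(C)[Si](Oc1ccc(/C=C/B2Oc3ccccc3O2)cc1)(C(C)C)C(C)C | intermediate
15 | [(E)-2-{4-[(triisopropylsilyl)oxy]phenyl}ethenyl]boronic acid | CC(C)[Si](Oc1ccc(/C=C/B(O)O)cc1)(C(C)C)C(C)C | intermediate
16 | (E)-1-[(3S)-7-methoxy-2,2-dimethyl-3,5-bis(triisopropylsilyloxy)chroman-8-yl]-3-{4-[(triisopropylsilyl)oxy]phenyl}prop-2-en-1-one | COc1cc(O[Si](C(C)C)(C(C)C)C(C)C)c2c(c1C(=O)/C=C/c1ccc(O[Si](C(C)C)(C(C)C)C(C)C)cc1)OC(C)(C)[C@@H](O[Si](C(C)C)(C(C)C)C(C)C)C2 | intermediate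
17 | (E)-1-[(3S)-3,5-dihydroxy-7-methoxy-2,2-dimethylchroman-8-yl]-3-(4-hydroxyphenyl)prop-2-en-1-one | COc1cc(O)c2c(c1C(=O)/C=C/c1ccc(O)cc1)OC(C)(C)[C@@H](O)C2 | target

**Step count and risks**

Total steps: 10. Longest linear sequence: 8 (steps 1–6, 9, 10).

Steps most likely to fail:

1. Step 9. The catalytic cycle may stall after oxidative addition at the crowded C8 position, leading to CO-free direct coupling or protodeiodination, or the alkenylboronic acid may be lost by protodeboronation before it meets the hindered aroyl–Pd. The fallback installs the acyl carbon stoichiometrically and makes the same C(=O)–Cα bond by a Weinreb ketone synthesis. Iodide 11 is converted by iodine–lithium exchange (t-BuLi, THF, −78 °C) into aryllithium 10, which is trapped with N-methoxy-N-methylcarbamoyl chloride to give the Weinreb amide F1. Boronic acid 15 is converted with NIS in MeCN (iododeboronation with retention) into the (E)-vinyl iodide F2, which with t-BuLi at −78 °C gives the (E)-styryllithium F3. Addition of F3 to F1 should return the route at enone 16.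

2. Step 4. The protonated epoxide may be opened by methanol before a phenolic oxygen engages, or the ring may close 5-exo to the dihydrobenzofuran carbinol. The fallback frees the phenols before the epoxide exists and re-masks them with fluoride-labile groups. From prenyl arene 5, HCl/MeOH gives 5-methoxy-2-prenylresorcinol F4, TBSCl/imidazole gives the bis-TBS ether F5, and the same ent-Shi epoxidation gives the silylated (S)-epoxide F6. Buffered fluoride (TBAF/AcOH, which forms no phenoxide and so avoids base-type 5-exo opening) liberates the epoxy diphenol F7. F7 is closed 6-endo with catalytic CSA in CH2Cl2, a medium without external nucleophile, to rejoin the route at diol 8.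

3. Step 6. The deprotonation may lack site selectivity (competing C6 lithiation with O→C silyl migration), or the base may attack silicon. The fallback replaces metalation by electrophilic substitution directed by the free phenol. From diol 8, NIS (CH2Cl2, −78 °C) should iodinate para to the 5-OH, that is at C8, to give the iodo diol F8. Bis-silylation of F8 with TIPSOTf/2,6-lutidine returns the route at iodide 11.

**Further compounds**

F1 | step 9 | (3S)-N,7-dimethoxy-N,2,2-trimethyl-3,5-bis(triisopropylsilyloxy)chromane-8-carboxamide | COc1cc(O[Si](C(C)C)(C(C)C)C(C)C)c2c(c1C(=O)N(C)OC)OC(C)(C)[C@@H](O[Si](C(C)C)(C(C)C)C(C)C)C2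
F2 | step 9 | {4-[(E)-2-iodoethenyl]phenoxy}triisopropylsilane | CC(C)[Si](Oc1ccc(/C=C/I)cc1)(C(C)C)C(C)C
F3 | step 9 | [(E)-2-{4-[(triisopropylsilyl)oxy]phenyl}ethenyl]lithium | CC(C)[Si](Oc1ccc(/C=C/[Li])cc1)(C(C)C)C(C)C
F4 | step 4 | 5-methoxy-2-(3-methylbut-2-en-1-yl)benzene-1,3-diol | COc1cc(O)c(CC=C(C)C)c(O)c1
F5 | step 4 | 1,3-bis(tert-butyldimethylsilyloxy)-5-methoxy-2-(3-methylbut-2-en-1-yl)benzene | COc1cc(O[Si](C)(C)C(C)(C)C)c(CC=C(C)C)c(O[Si](C)(C)C(C)(C)C)c1
F6 | step 4 | (3S)-3-[2,6-bis(tert-butyldimethylsilyloxy)-4-methoxybenzyl]-2,2-dimethyloxirane | CC1(C)O[C@H]1Cc1c(O[Si](C)(C)C(C)(C)C)cc(OC)cc1O[Si](C)(C)C(C)(C)C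
F7 | step 4 | 2-{[(2S)-3,3-dimethyloxiran-2-yl]methyl}-5-methoxybenzene-1,3-diol | CC1(C)O[C@H]1Cc1c(O)cc(OC)cc1O
F8 | step 6 | (3S)-8-iodo-7-methoxy-2,2-dimethylchromane-3,5-diol | COc1cc(O)c2c(c1I)OC(C)(C)[C@@H](O)C2
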